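The numbers in the tables are simulated on assumed constants; the scatter is artificial.

- In percent of the substrate charged, the larch and birch runs start alike, so we reckon with the fraction left and not the fraction made.

in all of them: gas phase 110 mM (held)
- larch: substrate 0.42 M; run made earlier
- birch: substrate 0.66 M; run made earlier
- flask: substrate 0.30 M; time 3.0 min

| run | time / min | target / % | substrate / % |
|---|---|---|---|
| larch | 0.500 | 2.7 | 97.3 |
| larch | 1.00 | 5.6 | 93.4 |
| larch | 1.50 | 7.0 | 90.6 |
| larch | 2.00 | 10.7 | 86.7 |
| larch | 2.50 | 11.8 | 82.2 |
| larch | 3.00 | 14.9 | 78.9 |
| larch | 4.00 | 17.4 | 71.6 |
| birch | 0.250 | 2.0 | 98.8 |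
| birch | 0.417 | 2.9 | 97.0 |
| birch | 0.667 | 2.4 | 95.3 |
| birch | 1.00 | 5.5 | 93.3 |
| birch | 1.50 | 7.2 | 89.6 |
| birch | 2.50 | 11.0 | 82.4 |
| birch | 4.00 | 14.8 | 69.7 |

(each reading ± 0.5 percentage points)
- what was read earlier has a scatter of 0.5 percentage points, one standard deviation
- at the start none of the gas phase is in solution
- how much target there is at 3.0 min, in percent of the substrate charged
- the change that raises the amount of target at 3.0 min, in percent of the substrate charged most ("none" if none brings more than 2 percentage points) (Sunday's / Wednesday's / none)
- amount of target at 3.0 min, in percent of the substrate charged, after Sunday's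

- We define the loss constant λ as minus the natural logarithm of the fraction of substrate left, divided by the time. At 1.00 min larch gives 0.0683 /min and birch 0.0694 /min, alike at different charges, so the early loss looks pseudo-first-order. We carry their mean, λ = 0.0688 /min.
- But λ may not hold later. Over 3.0 min it leaves 81.3%, while larch reads 78.9%, a difference of 2.4 percentage points against a scatter of 0.5 points. So we read a second, later loss of substrate and keep λ for the main step, which we reckon makes 18.7% in that time.
- Larch holds 14.9% of target then, but the flask is charged less, so its losses may be smaller. Between larch and birch, target differs by 2.6 points at 4.00 min; scaled to the flask's smaller charge step, that gives a rough 16.2%. We commit to 15.5% for the flask.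
- Could the gas-free start matter? Birch reads 2.0% of target at 0.250 min, and λ predicts 1.71%, so we see no lag. We expect Sunday's to change little.
- If λ follows dissolved gas, which no run tested, Wednesday's squares the fraction left to 66.2%. That adds 15 points made, more than the 2 points margin, so we choose it.
- The forecast gave 15%, Wednesday's and 15.2%, its target below ours: “Doubling transfer should therefore do almost nothing”.
- The flask gives 14.7% of target; Wednesday's adds 11 points, and Sunday's gives 14.8%.

    gas phase ⇌ dissolved gas, rate k1*(csat - [dissolved gas]) (kL = 23.0 /min)
    substrate + dissolved gas → target (k = 0.640 /M/min)
    dissolved gas + target → over-reacted product (k = 0.170 /M/min)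
    target → over-reaction product (k = 0.0510 /min)
    substrate + target → side product (k = 0.330 /M/min)

- Dissolved gas in the flask stood at 99.2% of saturation at 1.50 min, and the slowness of transfer barely moves the target. Side product counts as two, so we divide its percentage by 2. Adding target, over-reacted product, over-reaction product and that quotient gives 18.5% for the flask, against 18.7% from λ. The neighbour charged with 1.2 M holds 10.2% of target, yet the same sum there gives 17.8%.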